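Crocoxanthin, (3R,6'R)-7,8-didehydro-β,ε-caroten-3-ol: retrosynthetic overview

1. Cut C11=C12 into two aldehydes: a C15 enynal (hydroxy-ring half) and a C25 hexaenal (ε-ring half). In the forward sense the C11 carbonyl carbon becomes a carbon nucleophile (tosylhydrazone → diazoalkene → phosphite ylide) and attacks the C12 carbonyl carbon.
2. C25 hexaenal ⇒ (R)-α-ionone + vinyl Grignard (C15 phosphonium salt) + C10 dialdehyde (Wittig at C11'=C12').
3. C15 enynal ⇒ ring enol triflate + (E)-3-methylpent-2-en-4-yn-1-ol (Sonogashira at C6–C7), then allylic oxidation.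
4. Ring enol triflate ⇒ ketoisophorone. Asymmetric transfer hydrogenation sets C3, and conjugate reduction with enolate triflation places C5=C6.
5. No ring is formed. Both six-membered rings come intact with the starting materials, and C6' is bought with α-ionone.

Assumption: (R)-α-ionone is bought as the fermentation-derived flavour-grade single enantiomer (racemic α-ionone would first need a resolution); chain positions use carotenoid numbering, and all polyene steps run under argon in dim light.

Step 1
Reactants: 1 ketoisophorone (2,6,6-trimethylcyclohex-2-ene-1,4-dione)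
Product: 2 (4S)-4-hydroxy-2,6,6-trimethylcyclohex-2-en-1-one
Conditions: RuCl[(S,S)-TsDPEN](p-cymene) (0.5 mol %), KOH (1 mol %), i-PrOH, 20 °C
Reagents that add atoms: none
Why: In this Noyori asymmetric transfer hydrogenation only the unhindered C4 carbonyl is reduced (C1 is shielded by the gem-dimethyl and the vinylic methyl), and with the alkenyl flank playing the aryl role in the usual CH/π model the (S,S) catalyst gives the 4S alcohol, which is the later 3R centre of the target (only the CIP ranking of the ring carbons changes).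

Step 2
Reactants: 2 (4S)-4-hydroxy-2,6,6-trimethylcyclohex-2-en-1-one
Product: 3 (4S)-4-[(tert-butyldimethylsilyl)oxy]-2,6,6-trimethylcyclohex-2-en-1-one
Conditions: TBSCl, imidazole, DMF, rt
Reagents that add atoms: tert-butyldimethylsilyl chloride, CC(C)(C)[Si](C)(C)Cl
Why: Imidazole-promoted silylation of a secondary alcohol masks the OH against hydride, enolate triflation and the carbene step without touching the stereocentre.

Step 3
Reactants: 3 (4S)-4-[(tert-butyldimethylsilyl)oxy]-2,6,6-trimethylcyclohex-2-en-1-one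
Product: 5 (4R)-4-[(tert-butyldimethylsilyl)oxy]-2,6,6-trimethylcyclohex-1-en-1-yl trifluoromethanesulfonate, via lithium enolate 4 (not isolated)
Conditions: L-Selectride (1.1 equiv), THF, −78 °C; then PhNTf2, −78 °C → rt
Reagents that add atoms: N-phenylbis(trifluoromethanesulfonimide), O=S(=O)(C(F)(F)F)N(c1ccccc1)S(=O)(=O)C(F)(F)F; L-Selectride, [Li+].CCC(C)[BH-](C(C)CC)C(C)CC (its lithium stays only in 4)
Why: A β-unsubstituted cyclohexenone with a hindered carbonyl takes Selectride hydride in the 1,4 sense (conjugate reduction), which gives the tetrasubstituted enolate regiospecifically, and O-triflation fixes the later C5=C6 double bond while the silyloxy carbon is untouched.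

Step 4
Reactants: 5 (4R)-4-[(tert-butyldimethylsilyl)oxy]-2,6,6-trimethylcyclohex-1-en-1-yl trifluoromethanesulfonate; 6 (2E)-3-methylpent-2-en-4-yn-1-ol
Product: 7 (2E)-5-{(4R)-4-[(tert-butyldimethylsilyl)oxy]-2,6,6-trimethylcyclohex-1-en-1-yl}-3-methylpent-2-en-4-yn-1-ol
Conditions: Pd(PPh3)4 (5 mol %), CuI (10 mol %), i-Pr2NH, DMF, rt
Reagents that add atoms: none
Why: In this Sonogashira coupling zerovalent palladium inserts into the vinyl C–OTf bond and the copper acetylide of 6 delivers the enyne, so the 9E geometry bought with 6 is kept.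

Step 5
Reactants: 7 (2E)-5-{(4R)-4-[(tert-butyldimethylsilyl)oxy]-2,6,6-trimethylcyclohex-1-en-1-yl}-3-methylpent-2-en-4-yn-1-ol
Product: 9 (E)-N-tosylhydrazone of (2E)-5-{(4R)-4-[(tert-butyldimethylsilyl)oxy]-2,6,6-trimethylcyclohex-1-en-1-yl}-3-methylpent-2-en-4-ynal, via C15 enynal 8 (not isolated)
Conditions: MnO2, CH2Cl2, rt; filter; TsNHNH2, MeOH, rt
Reagents that add atoms: 4-methylbenzenesulfonohydrazide, Cc1ccc(cc1)S(=O)(=O)NN
Why: MnO2 oxidises only the primary allylic alcohol without E/Z leakage, and hydrazone condensation then turns the enal into a crystalline, storable precursor of the C11 carbon nucleophile.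

Step 6
Reactants: 10 (R)-α-ionone, (3E)-4-[(1R)-2,6,6-trimethylcyclohex-2-en-1-yl]but-3-en-2-one
Product: 11 vinyl-α-ionol, (1E)-3-methyl-1-[(1R)-2,6,6-trimethylcyclohex-2-en-1-yl]penta-1,4-dien-3-ol (both carbinol epimers)
Conditions: CH2=CHMgBr, THF, −20 → 0 °C; then H2O
Reagents that add atoms: vinylmagnesium bromide, C=C[Mg]Br
Why: Grignard 1,2-addition to the enone carbonyl outruns γ-deprotonation at low temperature, so C6' stays R, and the new carbinol centre is a mixture that step 7 erases.

Step 7
Reactants: 11 vinyl-α-ionol; 12 (2E,4E,6E)-2,7-dimethylocta-2,4,6-trienedial (C10 dialdehyde, 1.5 equiv)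
Product: 14 (2E,4E,6E,8E,10E,12E)-2,7,11-trimethyl-13-[(1R)-2,6,6-trimethylcyclohex-2-en-1-yl]trideca-2,4,6,8,10,12-hexaenal, via C15 phosphonium bromide 13 (not isolated)
Conditions: PPh3·HBr, MeOH, rt; then 12, NaOMe, CH2Cl2/MeOH, 0 °C → rt; EtOH, 70 °C, 2 h (Z → E); crystallise
Reagents that add atoms: triphenylphosphine hydrobromide, [Br-].c1ccc(cc1)[PH+](c1ccccc1)c1ccccc1 (its atoms stay only in 13)
Why: The tertiary bis-allylic alcohol ionises and phosphine attacks the primary terminus (allylic transposition) to give the 9'E salt, whose ylide undergoes a Wittig reaction with one aldehyde of the excess dialdehyde; the hindered 11'Z isomer relaxes to E on warming and C6' is not touched.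

Step 8
Reactants: 9 C15 enynal N-tosylhydrazone (1.3 equiv); 14 C25 hexaenal
Product: 19 crocoxanthin (3R,6'R)-7,8-didehydro-β,ε-caroten-3-ol, via hydrazone sodium salt 15 (not isolated), via diazoalkene 16 (not isolated), via phosphite ylide 17 (not isolated), via crocoxanthin TBS ether 18 (not isolated)
Conditions: NaHMDS (1.0 equiv to 9), toluene, 0 °C; then 14, Fe(TPP)Cl (2 mol %, TPP = tetraphenylporphyrinate), BnEt3NCl (10 mol %), P(OMe)3 (1.5 equiv), 40 °C, dark; then Bu4NF, THF, rt
Reagents that add atoms: sodium hexamethyldisilazide, [Na+].C[Si](C)(C)[N-][Si](C)(C)C (its sodium stays only in 15); trimethyl phosphite, COP(OC)OC (its atoms stay only in 17)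
Why: Proposed new method: at 40 °C the phase-transferred salt 15 expels sulfinate (Bamford–Stevens) to give diazoalkene 16, in which the former aldehyde carbon C11 is now the nucleophilic centre; Fe(TPP)Cl captures 16 as an iron carbene and passes the carbon to P(OMe)3, and the allylic phosphite ylide 17 adds to the C12 aldehyde carbon of 14 and collapses Wittig-fashion to the 11E alkene, so two carbonyl carbons are joined directly; the closest known reaction type is the iron-porphyrin/trimethyl phosphite olefination of aldehydes with aryl aldehyde tosylhydrazone salts (E above 95:5), and the extension is an enal-derived hydrazone whose methyl group cis to the diazo carbon slows the competing 1,5-closure to a 3H-pyrazole; no stereocentre is near the reacting atoms, and fluoride finally cleaves the Si–O bond.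

Compound list
1 | ketoisophorone, 2,6,6-trimethylcyclohex-2-ene-1,4-dione | CC1=CC(=O)CC(C)(C)C1=O | starting material
2 | (4S)-4-hydroxy-2,6,6-trimethylcyclohex-2-en-1-one | CC1=C[C@@H](O)CC(C)(C)C1=O | intermediate
3 | (4S)-4-[(tert-butyldimethylsilyl)oxy]-2,6,6-trimethylcyclohex-2-en-1-one | CC1=C[C@@H](O[Si](C)(C)C(C)(C)C)CC(C)(C)C1=O | intermediate
4 | lithium (4R)-4-[(tert-butyldimethylsilyl)oxy]-2,6,6-trimethylcyclohex-1-en-1-olate | [Li+].[O-]C1=C(C)C[C@@H](O[Si](C)(C)C(C)(C)C)CC1(C)C | intermediate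
5 | (4R)-4-[(tert-butyldimethylsilyl)oxy]-2,6,6-trimethylcyclohex-1-en-1-yl trifluoromethanesulfonate | FC(F)(F)S(=O)(=O)OC1=C(C)C[C@@H](O[Si](C)(C)C(C)(C)C)CC1(C)C | intermediate
6 | (2E)-3-methylpent-2-en-4-yn-1-ol | C#C/C(C)=C/CO | starting material
7 | (2E)-5-{(4R)-4-[(tert-butyldimethylsilyl)oxy]-2,6,6-trimethylcyclohex-1-en-1-yl}-3-methylpent-2-en-4-yn-1-ol | OC/C=C(\C)C#CC1=C(C)C[C@@H](O[Si](C)(C)C(C)(C)C)CC1(C)C | intermediate
8 | (2E)-5-{(4R)-4-[(tert-butyldimethylsilyl)oxy]-2,6,6-trimethylcyclohex-1-en-1-yl}-3-methylpent-2-en-4-ynal | O=C/C=C(\C)C#CC1=C(C)C[C@@H](O[Si](C)(C)C(C)(C)C)CC1(C)C | intermediate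
9 | (E)-N-tosylhydrazone of 8 | Cc1ccc(cc1)S(=O)(=O)N/N=C/C=C(\C)C#CC1=C(C)C[C@@H](O[Si](C)(C)C(C)(C)C)CC1(C)C | intermediate
10 | (R)-α-ionone, (3E)-4-[(1R)-2,6,6-trimethylcyclohex-2-en-1-yl]but-3-en-2-one | CC1=CCCC(C)(C)[C@H]1/C=C/C(C)=O | starting material
11 | vinyl-α-ionol, (1E)-3-methyl-1-[(1R)-2,6,6-trimethylcyclohex-2-en-1-yl]penta-1,4-dien-3-ol (carbinol epimers) | CC1=CCCC(C)(C)[C@H]1/C=C/C(C)(O)C=C | intermediate
12 | (2E,4E,6E)-2,7-dimethylocta-2,4,6-trienedial | O=C/C(C)=C/C=C/C=C(C)/C=O | starting material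
13 | {(2E,4E)-3-methyl-5-[(1R)-2,6,6-trimethylcyclohex-2-en-1-yl]penta-2,4-dien-1-yl}triphenylphosphonium bromide | [Br-].CC1=CCCC(C)(C)[C@H]1/C=C/C(C)=C/C[P+](c1ccccc1)(c1ccccc1)c1ccccc1 | intermediate
14 | (2E,4E,6E,8E,10E,12E)-2,7,11-trimethyl-13-[(1R)-2,6,6-trimethylcyclohex-2-en-1-yl]trideca-2,4,6,8,10,12-hexaenal | CC1=CCCC(C)(C)[C@H]1/C=C/C(C)=C/C=C/C(C)=C/C=C/C=C(C)/C=O | intermediate
15 | sodium salt of tosylhydrazone 9 | [Na+].Cc1ccc(cc1)S(=O)(=O)[N-]/N=C/C=C(\C)C#CC1=C(C)C[C@@H](O[Si](C)(C)C(C)(C)C)CC1(C)C | intermediate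
16 | (3E)-5-diazo-3-methylpent-3-en-1-ynyl derivative of the silyloxy ring (diazoalkene) | [N-]=[N+]=C/C=C(\C)C#CC1=C(C)C[C@@H](O[Si](C)(C)C(C)(C)C)CC1(C)C | intermediate
17 | trimethoxyphosphonium allylide at C11 (phosphite ylide) | COP(OC)(OC)=C/C=C(\C)C#CC1=C(C)C[C@@H](O[Si](C)(C)C(C)(C)C)CC1(C)C | intermediate
18 | crocoxanthin 3-O-tert-butyldimethylsilyl ether, all-E, (3R,6'R) | CC1=CCCC(C)(C)[C@H]1/C=C/C(C)=C/C=C/C(C)=C/C=C/C=C(C)/C=C/C=C(\C)C#CC1=C(C)C[C@@H](O[Si](C)(C)C(C)(C)C)CC1(C)C | intermediate
19 | crocoxanthin, all-E-(3R,6'R)-7,8-didehydro-β,ε-caroten-3-ol | CC1=CCCC(C)(C)[C@H]1/C=C/C(C)=C/C=C/C(C)=C/C=C/C=C(C)/C=C/C=C(\C)C#CC1=C(C)C[C@@H](O)CC1(C)C | target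

Total step count: 8.
Longest linear sequence: 6 steps (1 → 2 → 3 → 5 → 7 → 9 → 19). The ε-ring branch (10 → 11 → 14) joins at step 8.

Steps most likely to fail

Step 8 is the riskiest. Diazoalkene 16 may close to a 3H-pyrazole, ylide 17 may rearrange before it meets the weakly electrophilic hexaenal, or the iron carbene may attack the polyene. The fallback sets out from 7 and prepares the C11 carbanion from the alcohol oxidation level instead. PPh3·HBr in CH2Cl2 at 0 °C converts 7 into the allylic triphenylphosphonium bromide F1. Deprotonating F1 with NaOMe in CH2Cl2/MeOH in the presence of 14 is a classical Wittig olefination. It comes back to the route at 18, which is desilylated with Bu4NF as in step 8. The 11Z isomer is removed by chromatography, not by iodine equilibration, which would scramble 9E.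

Step 3 comes next. There may be some 1,2-reduction, or the borane-laden hindered enolate may triflate sluggishly. The fallback sets out from 3 and separates the two events. Hydrogenation of the ring double bond (H2, Pd/C, EtOAc) gives the saturated silyloxy ketone F2. Its only α-hydrogen is removed with LDA (THF, −78 °C), which comes back to the route at enolate 4, free of borane, and PhNTf2 then gives 5.

Step 1 is third, because the enantiomeric excess may be too low, the catalyst sense may prove opposite, or the ene-dione C=C may be reduced as well. The fallback sets out from 1 and relays the stereochemistry from a biocatalytic C=C reduction. Fermenting baker's yeast gives (6R)-levodione F3. Hydrogenation over Raney nickel reduces the unhindered carbonyl under substrate control to (4R,6R)-actinol F4, and the minor 4S epimer is removed by crystallisation. TBSCl/imidazole gives the silyl ether F5, and LDA followed by PhNTf2 comes back to the route at 5.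

Further compounds
F1 | step 8 | [(2E)-5-{(4R)-4-[(tert-butyldimethylsilyl)oxy]-2,6,6-trimethylcyclohex-1-en-1-yl}-3-methylpent-2-en-4-yn-1-yl]triphenylphosphonium bromide | [Br-].c1ccccc1[P+](c1ccccc1)(c1ccccc1)C/C=C(\C)C#CC1=C(C)C[C@@H](O[Si](C)(C)C(C)(C)C)CC1(C)C
F2 | step 3 | (4R)-4-[(tert-butyldimethylsilyl)oxy]-2,2,6-trimethylcyclohexan-1-one (C6 epimers) | CC1C[C@@H](O[Si](C)(C)C(C)(C)C)CC(C)(C)C1=O
F3 | step 1 | (6R)-2,2,6-trimethylcyclohexane-1,4-dione (levodione) | C[C@@H]1CC(=O)CC(C)(C)C1=O
F4 | step 1 | (4R,6R)-4-hydroxy-2,2,6-trimethylcyclohexan-1-one (actinol) | C[C@@H]1C[C@@H](O)CC(C)(C)C1=O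
F5 | step 1 | (4R,6R)-4-[(tert-butyldimethylsilyl)oxy]-2,2,6-trimethylcyclohexan-1-one | C[C@@H]1C[C@@H](O[Si](C)(C)C(C)(C)C)CC(C)(C)C1=O
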